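## Structural features

The target is a bicyclic sesquiterpene alcohol esterified with (E)-caffeic acid. A methylenecyclopentane (ring A, carbons CA1 to CA5, exocyclic CH2 on CA1, methyl on the quaternary CA5) is bonded through CA5 to the quaternary carbon CB1 of a cyclohexene (ring B, carbons CB1 to CB6), which carries a methyl on CB1, the CB3=CB4 double bond, a methyl on CB4 and the acyloxy group on CB5. CA5 (S) and CB1 (S) are adjacent all-carbon quaternary stereocentres, and the carbinol centre CB5 (S) stands 1,3 to CB1 with its oxygen trans to the CB1 methyl. The fragile groups are the free catechol (air, base), the allylic ester at CB5 (ionisation, hydrolysis) and the exocyclic 1,1-disubstituted alkene, which acid would move into ring A. The real difficulty is the bond between the two quaternary carbons and, above all, the configuration of CB1, which is stereogenic only because its ring arms CB2 and CB6 differ further along ring B. At the enone level ring B is a 2-methylcyclohex-2-enone (carbonyl CB5, methyl on CB4, alkene CB3=CB4) with CB1 at its 5-position, which is what results when a propyne unit (CB3, CB4 and the methyl) is inserted between the carbonyl carbon and one α-methylene of a 3,3-disubstituted cyclobutanone. The key step uses this: in the four-membered ketone CB1 is a prochiral ring carbon attached to CA5, and the choice of which CB5–CH2 bond is broken, made while the CB4–CB5 and CB2–CB3 bonds form, fixes CB1.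

## Logic of the disconnections

The ester C–O bond between the CB5 oxygen and the acyl carbon is cut first, together with the two aryl O–Si bonds that mask the catechol: 25 comes from 24, and 24 from 20 and 23. The catechol and the cinnamate are the most sensitive parts, so they are attached last. The cut separates a fifteen-carbon alcohol from an acid that is one operation away from 21 (through 22). The forward acylation must leave the CB5–O bond untouched, and the last deprotection must be mild enough for a free catechol and an allylic ester.

In 20 the exocyclic C=CH2 bond at CA1 is cut back to ketone 18 by way of silyl ether 19. The alkene is acid-labile and is therefore introduced after every acidic step. The price is a methylenation of a carbonyl flanked by two contiguous quaternary carbons, so the CB5 oxygen must be masked as an ether that resists a hot basic ylide and still comes off under neutral conditions.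

18 is traced to alcohol 17, and 17 to 15 by putting back the C–Si bond at CB3 and the O–Si bond at CA1 (16 lies between them); 15 is the silyl ether of 14. These are changes of functional and protecting groups only, but their order matters. The C–Si bond is broken by acid only after the CB5 carbonyl has been reduced and the oxygen protected, for two reasons: ipso-protonation of a carbonyl-conjugated vinylsilane would put a cation next to the carbonyl, and fluoride at the enone stage would also free the CA1 hydroxyl, which could add to CB3 of the enone. The forward step must cleave the vinylic C–Si and the alkyl O–Si bonds without ionising the allylic CB5–O bond or moving the CB3=CB4 alkene.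

The CB5–H bond of 14 is cut to give enone 13. This removes one stereocentre and brings ring B to the oxidation level at which it is recognisable as a ring-expanded cyclobutanone. The forward reduction must be a reagent-controlled 1,2-reduction that places the oxygen trans to the CB1 methyl.

In 13 the CB4–CB5 and CB2–CB3 bonds are cut, which takes out alkyne 12 and contracts ring B to cyclobutanone 11. One ring, two C–C bonds and the CB1 stereocentre disappear, and the partner is a commercial alkyne that already carries the CB4 methyl. The forward step must choose one of two diastereotopic ring bonds and orient the alkyne so that silicon ends up on CB3.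

11 is simplified by putting back two chlorines (10) and then cutting both ring bonds made in a [2+2] cycloaddition, which leads to alkene 7 and ketene 9, itself made from 8. This replaces the quaternary-substituted four-membered ring by a 1,1-disubstituted alkene. The cycloaddition must be regioselective on a hindered alkene and must tolerate the silyl ether in the presence of zinc salts.

The C=CH2 bond of 7 is cut to methyl ketone 6, and the acyl–CH3 bond of 6 to ester 4 (through 5). Both cuts are standard carbonyl chemistry and return the side chain to the ester of a β-hydroxy ester. The forward demand is a single addition of a one-carbon nucleophile to a hindered ester.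

Finally the O–Si bond of 4, the CA5–CH3 bond of 3 and the carbinol C–H bond of 2 are cut, ending at 1. CA5 is then set by 1,2-induction from the neighbouring carbinol, whose configuration comes from a catalytic asymmetric hydrogenation. The alkylation must occur anti to the alkoxide, and the hydrogenation must convert both enantiomers of the racemising keto ester into one carbinol configuration.

## Other disconnections considered

Alternative 1: The cut goes through CB1–CB2 and CA5–CA4, so that both quaternary carbons arise in one cationic cascade from the open-chain α-benzyloxy vinyl ketone A2, in which a (Z)-tetrasubstituted alkene carries a 1-hydroxycyclobutyl group. A chelating Lewis acid (TiCl4 or Me2AlCl) would bind the ketone and the benzyloxy oxygen, the alkene would attack the enone terminus CB2 through CB1 to close ring B, and the tertiary cation at CA5 would be quenched by semipinacol ring expansion of the cyclobutanol, closing ring A and giving diketone A1.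
- In its favour: the CA5/CB1 pair is made in one step with the relative configuration encoded in the alkene geometry, and the CB5 oxygen is present from the start in the required configuration.
- Better than the chosen plan on one point: the CA1 ketone is delivered directly, so no protecting-group and oxidation sequence is needed at CA1.
- Against it: a geometrically pure tetrasubstituted alkene is a hard target in itself; the facial sense rests on transfer from CB5 through a chelate whose preference is not assured; cations beside quaternary carbons invite proton loss and 1,2-shifts. After the cascade the CB4 ketone of A1 must still become the methyl-bearing CB3=CB4 alkene with the right regiochemistry beside a second ketone, and the benzyl ether must be removed without hydrogenation.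
- Comparison: mechanistically it is a polar cascade assembled from familiar elementary steps, which is at least as credible as an unprecedented ligand-controlled bond selection. Structurally it leaves ring B less advanced (no CB4 methyl, no alkene), whereas the chosen key step delivers enone, methyl and alkene together. The step counts should be similar, and the alternative wins only if A2 is short to make.

Alternative 2: The CB1 methyl is disconnected to a cyclopropane methylene and ring B to an arene: Birch reduction of an aryl methyl ether would supply the cyclohexenone from which allylic alcohol A4 is made. The forward key step is the hydroxyl-directed Simmons–Smith cyclopropanation (Et2Zn, CH2I2) of the CB1=CB6 alkene of A4, syn to the CB5 hydroxyl, to give A3; later reductive opening of the three-membered ring would turn the methylene into the CB1 methyl.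
- In its favour: directed cyclopropanation is among the most dependable diastereoselective reactions and is clearly more secure than the chosen key step. CA1 travels as a ketal at the correct oxidation level, which is equal to or better than the chosen plan at that position.
- Against it: CA5 and CB5 must be related beforehand, when A4 is made. The hydroxyl that directs the methylene ends up cis to the new methyl, whereas the target needs the oxygen trans, so CB5 must be inverted or taken through a ketone. The CB4 methyl and the CB3=CB4 alkene are still missing in A3.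
- Comparison: the mechanism is better established, but the step sets CB1 only and leaves most of ring B to be functionalised, so the sequence after the key step should be clearly longer than in the chosen plan.

Alternative 3: The CA1–CA5 bond is cut, and ring A closes by carbenoid C–H insertion. Rh2(OAc)4 would decompose the α-diazo-β-keto ester A6, derived from an enantiopure chiral-pool aldehyde, and the carbenoid at CA1 would insert into the tertiary CA5–H bond with retention to give keto ester A5.
- In its favour: 1,5-insertion to cyclopentanones is well established and stereospecific, so CA5 comes from an existing stereocentre without asymmetric catalysis. On the control of CA5 this is equal to or better than the chosen plan.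
- Against it: in A5 ring B carries a symmetrical ketal, so CB1 is not yet stereogenic. The central problem, differentiating the two arms of ring B relative to CA5, is postponed to a later desymmetrisation with no control element in place. The inserting C–H bond is hindered by the neighbouring quaternary carbon. The extra ring-A ketone must be removed, the ester carbon converted into the methylene, and methyl, alkene and carbinol all installed on ring B.
- Comparison: the key step is safer than that of the chosen plan, but it solves the easier stereocentre and leaves the harder one, so the total step count should be higher.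

Key step: step 8

Assumption: which enantiomer of the chiral ligand in step 8 favours the required ring bond cannot be predicted for this substrate; both are to be tried and the route is written for the matched one.
Remark: the precursor 11 and the product 13 were checked against the target and agree with it at CA5 and CB1. The CIP label of CB1 is R in 13 to 15 and S from 16 onwards only because silicon on CB3 raises the priority of the CB2 branch; the spatial arrangement is the same throughout.

## Route

Step 1
Reactants: 1 ethyl 2-oxocyclopentane-1-carboxylate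
Product: 2 ethyl (1R,2R)-2-hydroxycyclopentane-1-carboxylate
Conditions: H2 (80 atm), [RuCl(C6H6)((R)-BINAP)]Cl (cat.; BINAP = 2,2'-bis(diphenylphosphino)-1,1'-binaphthyl), CH2Cl2, 50 °C
Reagents that add atoms: none
Why: Noyori hydrogenation of a configurationally labile β-keto ester with dynamic kinetic resolution; the (R)-ligand should set the (2R)-carbinol, and the configuration at C1 of this trans ester is erased in step 2.

Step 2
Reactants: 2 ethyl (1R,2R)-2-hydroxycyclopentane-1-carboxylate
Product: 3 ethyl (1S,2R)-2-hydroxy-1-methylcyclopentane-1-carboxylate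
Conditions: LiN(iPr)2 (2.2 equiv), THF, −78 to −20 °C; then MeI, DMPU, −78 to 0 °C
Reagents that add atoms: iodomethane, CI
Why: Fráter–Seebach alkylation: the chelated dilithium alkoxide–enolate is methylated on the face anti to the alkoxide oxygen, so the methyl ends up trans and the ester carbon cis to the oxygen, which sets CA5.

Step 3
Reactants: 3 ethyl (1S,2R)-2-hydroxy-1-methylcyclopentane-1-carboxylate
Product: 4 ethyl (1S,2R)-2-[(tert-butyldimethylsilyl)oxy]-1-methylcyclopentane-1-carboxylate
Conditions: TBSOTf, 2,6-lutidine, CH2Cl2, 0 °C
Reagents that add atoms: tert-butyldimethylsilyl trifluoromethanesulfonate, CC(C)(C)[Si](C)(C)OS(=O)(=O)C(F)(F)F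
Why: Silylation of a hindered secondary alcohol with the silyl triflate; the ether protects the oxygen through the organolithium, ylide, zinc and nickel steps.

Step 4
Reactants: 4 ethyl (1S,2R)-2-[(tert-butyldimethylsilyl)oxy]-1-methylcyclopentane-1-carboxylate
Product: 6 1-[(1S,2R)-2-[(tert-butyldimethylsilyl)oxy]-1-methylcyclopentyl]ethan-1-one, via α-silyl ketone 5 (not isolated)
Conditions: Me3SiCH2Li (2.5 equiv), pentane/THF, 0 to 35 °C; then MeOH, 25 °C
Reagents that add atoms: (trimethylsilyl)methyllithium, [Li]C[Si](C)(C)C
Why: Acyl substitution of the ester gives the α-silyl ketone, which the second equivalent of the organolithium enolises, so no second addition occurs; methanol then cleaves the activated C–Si bond to leave the methyl ketone.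

Step 5
Reactants: 6 1-[(1S,2R)-2-[(tert-butyldimethylsilyl)oxy]-1-methylcyclopentyl]ethan-1-one
Product: 7 tert-butyldimethyl{[(1R,2R)-2-methyl-2-(prop-1-en-2-yl)cyclopentyl]oxy}silane
Conditions: Ph3PCH3Br, KOtBu, toluene, 80 °C
Reagents that add atoms: methyltriphenylphosphonium bromide, C[P+](c1ccccc1)(c1ccccc1)c1ccccc1.[Br-]
Why: Wittig methylenation; the ketone has no epimerisable α-stereocentre, and a salt-free ylide with heating should cope with the neopentyl hindrance.

Step 6
Reactants: 7 tert-butyldimethyl{[(1R,2R)-2-methyl-2-(prop-1-en-2-yl)cyclopentyl]oxy}silane; 8 trichloroacetyl chloride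
Product: 10 3-[(1R,2R)-2-[(tert-butyldimethylsilyl)oxy]-1-methylcyclopentyl]-2,2-dichloro-3-methylcyclobutan-1-one (both configurations at ring C3), via dichloroketene 9 (not isolated)
Conditions: Zn (activated), Et2O/DME, ultrasound, 20 °C
Reagents that add atoms: none
Why: [2+2] cycloaddition of dichloroketene (zinc dehalogenation of the acid chloride) to the only alkene; the carbonyl carbon bonds to the CH2 terminus and the CCl2 carbon to the disubstituted carbon, giving the 3,3-disubstituted ring. DME binds ZnCl2 and spares the silyl ether, and the new ring stereocentre is removed in step 7.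

Step 7
Reactants: 10 3-[(1R,2R)-2-[(tert-butyldimethylsilyl)oxy]-1-methylcyclopentyl]-2,2-dichloro-3-methylcyclobutan-1-one
Product: 11 3-[(1R,2R)-2-[(tert-butyldimethylsilyl)oxy]-1-methylcyclopentyl]-3-methylcyclobutan-1-one
Conditions: Zn, AcOH, 25 °C
Reagents that add atoms: none
Why: Reductive dechlorination of an α,α-dichloroketone by zinc in acetic acid; it returns ring C3 to a prochiral carbon and gives the substrate of the key step.

Step 8
Reactants: 11 3-[(1R,2R)-2-[(tert-butyldimethylsilyl)oxy]-1-methylcyclopentyl]-3-methylcyclobutan-1-one; 12 trimethyl(prop-1-yn-1-yl)silane [1-(trimethylsilyl)propyne]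
Product: 13 (5R)-5-[(1R,2R)-2-[(tert-butyldimethylsilyl)oxy]-1-methylcyclopentyl]-2,5-dimethyl-3-(trimethylsilyl)cyclohex-2-en-1-one
Conditions: Ni(cod)2 (10 mol%), 2-(dicyclohexylphosphino)-2'-methoxy-1,1'-binaphthyl (20 mol%, matched enantiomer), toluene, 90 °C, slow addition of 12
Reagents that add atoms: none
Why: Proposed new method: Ni(cod)2 with a bulky, electron-rich chiral monophosphine should couple the strained carbonyl of 11 with 12 by oxidative cyclisation to an oxanickelacyclopentene in which the methyl-bearing alkyne carbon is bonded to CB5 and the silyl-bearing carbon to nickel (C–C bond formation at the less hindered terminus, α-silyl stabilisation of the C–Ni bond). Strain-driven β-carbon elimination then breaks one CB5–CH2 bond to give a seven-membered nickelacycle, and C(sp2)–C(sp3) reductive elimination joins CB3 to CB2. The closest known reaction type is the intermolecular insertion of internal alkynes into 3,3-disubstituted cyclobutanones catalysed by zerovalent nickel and a trialkylphosphine, which gives cyclohex-2-enones; what has no precedent is a ligand that must choose between two ring bonds. Ring B is closed by this two-carbon ring expansion (formal [4+2]), the ring-closing bond CB2–CB3 being made by the reductive elimination. The new stereocentre CB1 is defined at the β-carbon elimination: CA5 and CA1 make the two CB5–CH2 bonds diastereotopic, and the chiral ligand is meant to reinforce or override this weak substrate bias so that the (5R)-enone results. The step needs bond selection, to be secured by the ligand, and alkyne orientation, to be secured by the silyl group; the silyl ether is inert, and slow addition of 12 limits its oligomerisation.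

Step 9
Reactants: 13 (5R)-5-[(1R,2R)-2-[(tert-butyldimethylsilyl)oxy]-1-methylcyclopentyl]-2,5-dimethyl-3-(trimethylsilyl)cyclohex-2-en-1-one
Product: 14 (1S,5R)-5-[(1R,2R)-2-[(tert-butyldimethylsilyl)oxy]-1-methylcyclopentyl]-2,5-dimethyl-3-(trimethylsilyl)cyclohex-2-en-1-ol
Conditions: (R)-tetrahydro-1-methyl-3,3-diphenyl-1H,3H-pyrrolo[1,2-c][1,3,2]oxazaborole (0.5 equiv), catecholborane, toluene, −78 °C
Reagents that add atoms: none
Why: Corey–Bakshi–Shibata reduction: the ketone binds the oxazaborolidine boron through the lone pair on the CB6 side, the fully substituted alkenyl arm acting as the large group, and hydride is delivered within the complex to the face that gives the (1S)-alcohol with oxygen trans to the CB1 methyl. Reducing before the C–Si bond is cleaved keeps the alkene tetrasubstituted, hence safe from hydroboration, and removes the carbonyl that would block the later ipso-protonation.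

Step 10
Reactants: 14 (1S,5R)-5-[(1R,2R)-2-[(tert-butyldimethylsilyl)oxy]-1-methylcyclopentyl]-2,5-dimethyl-3-(trimethylsilyl)cyclohex-2-en-1-ol
Product: 15 tert-butyl{[(1S,5R)-5-[(1R,2R)-2-[(tert-butyldimethylsilyl)oxy]-1-methylcyclopentyl]-2,5-dimethyl-3-(trimethylsilyl)cyclohex-2-en-1-yl]oxy}diphenylsilane
Conditions: TBDPSCl, imidazole, DMAP (cat.), DMF, 40 °C
Reagents that add atoms: tert-butyl(chloro)diphenylsilane, CC(C)(C)[Si](Cl)(c1ccccc1)c1ccccc1
Why: Silyl ether formation; the diphenyl-tert-butylsilyl group is chosen because it resists the acid of step 11 and the ylide of step 13 and is removed by fluoride in step 14.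

Step 11
Reactants: 15 tert-butyl{[(1S,5R)-5-[(1R,2R)-2-[(tert-butyldimethylsilyl)oxy]-1-methylcyclopentyl]-2,5-dimethyl-3-(trimethylsilyl)cyclohex-2-en-1-yl]oxy}diphenylsilane
Product: 17 (1R,2R)-2-[(1S,5S)-5-[(tert-butyldiphenylsilyl)oxy]-1,4-dimethylcyclohex-3-en-1-yl]-2-methylcyclopentan-1-ol, via protodesilylated bis-silyl ether 16 (not isolated)
Conditions: TFA, CH2Cl2, 0 °C; then p-TsOH·H2O, MeOH, 25 °C
Reagents that add atoms: none
Why: Electrophilic protodesilylation of a vinylsilane: ipso-protonation at CB3 gives the tertiary β-silyl cation at CB4, and loss of silicon leaves the CB3=CB4 alkene where it was. Acid methanolysis then removes the alkyl tert-butyldimethylsilyl ether, while the far more acid-stable and weakly basic diphenyl-tert-butylsilyl ether at CB5 should stay and should not ionise.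

Step 12
Reactants: 17 (1R,2R)-2-[(1S,5S)-5-[(tert-butyldiphenylsilyl)oxy]-1,4-dimethylcyclohex-3-en-1-yl]-2-methylcyclopentan-1-ol
Product: 18 (2R)-2-[(1S,5S)-5-[(tert-butyldiphenylsilyl)oxy]-1,4-dimethylcyclohex-3-en-1-yl]-2-methylcyclopentan-1-one
Conditions: DMP, CH2Cl2, 25 °C
Reagents that add atoms: none
Why: Dess–Martin oxidation of a hindered secondary alcohol under non-aqueous, nearly neutral conditions; the α-carbon CA5 is quaternary and cannot epimerise.

Step 13
Reactants: 18 (2R)-2-[(1S,5S)-5-[(tert-butyldiphenylsilyl)oxy]-1,4-dimethylcyclohex-3-en-1-yl]-2-methylcyclopentan-1-one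
Product: 19 tert-butyl{[(1S,5S)-2,5-dimethyl-5-[(1S)-1-methyl-2-methylidenecyclopentyl]cyclohex-2-en-1-yl]oxy}diphenylsilane
Conditions: Ph3PCH3Br, KOtBu, toluene, 90 °C
Reagents that add atoms: methyltriphenylphosphonium bromide, C[P+](c1ccccc1)(c1ccccc1)c1ccccc1.[Br-]
Why: Wittig methylenation under forcing, salt-free conditions of the kind used for α-quaternary ketones; the silyl ether is inert to the ylide and no stereocentre is at risk.

Step 14
Reactants: 19 tert-butyl{[(1S,5S)-2,5-dimethyl-5-[(1S)-1-methyl-2-methylidenecyclopentyl]cyclohex-2-en-1-yl]oxy}diphenylsilane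
Product: 20 (1S,5S)-2,5-dimethyl-5-[(1S)-1-methyl-2-methylidenecyclopentyl]cyclohex-2-en-1-ol
Conditions: TBAF, THF, 25 °C
Reagents that add atoms: none
Why: Fluoride cleavage of the silyl ether; the non-acidic conditions leave the exocyclic alkene and the allylic alcohol untouched.

Step 15
Reactants: 21 (2E)-3-(3,4-dihydroxyphenyl)prop-2-enoic acid (caffeic acid)
Product: 23 (2E)-3-{3,4-bis[(tert-butyldimethylsilyl)oxy]phenyl}prop-2-enoic acid, via tris-silyl derivative 22 (not isolated)
Conditions: TBSCl (3.5 equiv), imidazole, DMF, 25 °C; then AcOH/H2O/THF, 25 °C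
Reagents that add atoms: tert-butyl(chloro)dimethylsilane, CC(C)(C)[Si](C)(C)Cl
Why: Exhaustive silylation followed by selective hydrolysis of the labile silyl ester frees the carboxylic acid and keeps the catechol masked.

Step 16
Reactants: 20 (1S,5S)-2,5-dimethyl-5-[(1S)-1-methyl-2-methylidenecyclopentyl]cyclohex-2-en-1-ol; 23 (2E)-3-{3,4-bis[(tert-butyldimethylsilyl)oxy]phenyl}prop-2-enoic acid
Product: 24 (1S,5S)-2,5-dimethyl-5-[(1S)-1-methyl-2-methylidenecyclopentyl]cyclohex-2-en-1-yl (2E)-3-{3,4-bis[(tert-butyldimethylsilyl)oxy]phenyl}prop-2-enoate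
Conditions: EDC·HCl, DMAP, CH2Cl2, 25 °C
Reagents that add atoms: none
Why: Steglich esterification (carbodiimide activation, acyl transfer by DMAP); the C–O bond of the alcohol is not broken, so CB5 is retained and no allylic transposition is expected.

Step 17
Reactants: 24 (1S,5S)-2,5-dimethyl-5-[(1S)-1-methyl-2-methylidenecyclopentyl]cyclohex-2-en-1-yl (2E)-3-{3,4-bis[(tert-butyldimethylsilyl)oxy]phenyl}prop-2-enoate
Product: 25 (1S,5S)-2,5-dimethyl-5-[(1S)-1-methyl-2-methylidenecyclopentyl]cyclohex-2-en-1-yl (2E)-3-(3,4-dihydroxyphenyl)prop-2-enoate
Conditions: TBAF, AcOH, THF, 0 °C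
Reagents that add atoms: none
Why: Buffered fluoride removes the two aryl silyl ethers at low temperature; acetic acid protonates the catecholate at once, which protects it from oxidation and the ester from cleavage.

## Compound list

1 | ethyl 2-oxocyclopentane-1-carboxylate | CCOC(=O)C1CCCC1=O | starting material
2 | ethyl (1R,2R)-2-hydroxycyclopentane-1-carboxylate | O[C@@H]1CCC[C@H]1C(=O)OCC | intermediate
3 | ethyl (1S,2R)-2-hydroxy-1-methylcyclopentane-1-carboxylate | O[C@@H]1CCC[C@]1(C)C(=O)OCC | intermediate
4 | ethyl (1S,2R)-2-[(tert-butyldimethylsilyl)oxy]-1-methylcyclopentane-1-carboxylate | CC(C)(C)[Si](C)(C)O[C@@H]1CCC[C@]1(C)C(=O)OCC | intermediate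
5 | 1-[(1S,2R)-2-[(tert-butyldimethylsilyl)oxy]-1-methylcyclopentyl]-2-(trimethylsilyl)ethan-1-one | CC(C)(C)[Si](C)(C)O[C@@H]1CCC[C@]1(C)C(=O)C[Si](C)(C)C | intermediate
6 | 1-[(1S,2R)-2-[(tert-butyldimethylsilyl)oxy]-1-methylcyclopentyl]ethan-1-one | CC(C)(C)[Si](C)(C)O[C@@H]1CCC[C@]1(C)C(C)=O | intermediate
7 | tert-butyldimethyl{[(1R,2R)-2-methyl-2-(prop-1-en-2-yl)cyclopentyl]oxy}silane | CC(C)(C)[Si](C)(C)O[C@@H]1CCC[C@]1(C)C(C)=C | intermediate
8 | trichloroacetyl chloride | O=C(Cl)C(Cl)(Cl)Cl | starting material
9 | dichloroketene | ClC(Cl)=C=O | intermediate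
10 | 3-[(1R,2R)-2-[(tert-butyldimethylsilyl)oxy]-1-methylcyclopentyl]-2,2-dichloro-3-methylcyclobutan-1-one (both configurations at ring C3) | CC(C)(C)[Si](C)(C)O[C@@H]1CCC[C@]1(C)C1(C)CC(=O)C1(Cl)Cl | intermediate
11 | 3-[(1R,2R)-2-[(tert-butyldimethylsilyl)oxy]-1-methylcyclopentyl]-3-methylcyclobutan-1-one | CC(C)(C)[Si](C)(C)O[C@@H]1CCC[C@]1(C)C1(C)CC(=O)C1 | intermediate
12 | trimethyl(prop-1-yn-1-yl)silane [1-(trimethylsilyl)propyne] | CC#C[Si](C)(C)C | starting material
13 | (5R)-5-[(1R,2R)-2-[(tert-butyldimethylsilyl)oxy]-1-methylcyclopentyl]-2,5-dimethyl-3-(trimethylsilyl)cyclohex-2-en-1-one | CC(C)(C)[Si](C)(C)O[C@@H]1CCC[C@]1(C)[C@@]1(C)CC([Si](C)(C)C)=C(C)C(=O)C1 | intermediate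
14 | (1S,5R)-5-[(1R,2R)-2-[(tert-butyldimethylsilyl)oxy]-1-methylcyclopentyl]-2,5-dimethyl-3-(trimethylsilyl)cyclohex-2-en-1-ol | CC(C)(C)[Si](C)(C)O[C@@H]1CCC[C@]1(C)[C@@]1(C)CC([Si](C)(C)C)=C(C)[C@@H](O)C1 | intermediate
15 | tert-butyl{[(1S,5R)-5-[(1R,2R)-2-[(tert-butyldimethylsilyl)oxy]-1-methylcyclopentyl]-2,5-dimethyl-3-(trimethylsilyl)cyclohex-2-en-1-yl]oxy}diphenylsilane | CC(C)(C)[Si](C)(C)O[C@@H]1CCC[C@]1(C)[C@@]1(C)CC([Si](C)(C)C)=C(C)[C@@H](O[Si](c2ccccc2)(c2ccccc2)C(C)(C)C)C1 | intermediate
16 | tert-butyl{[(1S,5S)-5-[(1R,2R)-2-[(tert-butyldimethylsilyl)oxy]-1-methylcyclopentyl]-2,5-dimethylcyclohex-2-en-1-yl]oxy}diphenylsilane | CC(C)(C)[Si](C)(C)O[C@@H]1CCC[C@]1(C)[C@@]1(C)CC=C(C)[C@@H](O[Si](c2ccccc2)(c2ccccc2)C(C)(C)C)C1 | intermediate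
17 | (1R,2R)-2-[(1S,5S)-5-[(tert-butyldiphenylsilyl)oxy]-1,4-dimethylcyclohex-3-en-1-yl]-2-methylcyclopentan-1-ol | O[C@@H]1CCC[C@]1(C)[C@@]1(C)CC=C(C)[C@@H](O[Si](c2ccccc2)(c2ccccc2)C(C)(C)C)C1 | intermediate
18 | (2R)-2-[(1S,5S)-5-[(tert-butyldiphenylsilyl)oxy]-1,4-dimethylcyclohex-3-en-1-yl]-2-methylcyclopentan-1-one | O=C1CCC[C@]1(C)[C@@]1(C)CC=C(C)[C@@H](O[Si](c2ccccc2)(c2ccccc2)C(C)(C)C)C1 | intermediate
19 | tert-butyl{[(1S,5S)-2,5-dimethyl-5-[(1S)-1-methyl-2-methylidenecyclopentyl]cyclohex-2-en-1-yl]oxy}diphenylsilane | C=C1CCC[C@]1(C)[C@@]1(C)CC=C(C)[C@@H](O[Si](c2ccccc2)(c2ccccc2)C(C)(C)C)C1 | intermediate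
20 | (1S,5S)-2,5-dimethyl-5-[(1S)-1-methyl-2-methylidenecyclopentyl]cyclohex-2-en-1-ol | C=C1CCC[C@]1(C)[C@@]1(C)CC=C(C)[C@@H](O)C1 | intermediate
21 | (2E)-3-(3,4-dihydroxyphenyl)prop-2-enoic acid (caffeic acid) | OC(=O)/C=C/c1ccc(O)c(O)c1 | starting material
22 | tert-butyldimethylsilyl (2E)-3-{3,4-bis[(tert-butyldimethylsilyl)oxy]phenyl}prop-2-enoate | CC(C)(C)[Si](C)(C)OC(=O)/C=C/c1ccc(O[Si](C)(C)C(C)(C)C)c(O[Si](C)(C)C(C)(C)C)c1 | intermediate
23 | (2E)-3-{3,4-bis[(tert-butyldimethylsilyl)oxy]phenyl}prop-2-enoic acid | OC(=O)/C=C/c1ccc(O[Si](C)(C)C(C)(C)C)c(O[Si](C)(C)C(C)(C)C)c1 | intermediate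
24 | (1S,5S)-2,5-dimethyl-5-[(1S)-1-methyl-2-methylidenecyclopentyl]cyclohex-2-en-1-yl (2E)-3-{3,4-bis[(tert-butyldimethylsilyl)oxy]phenyl}prop-2-enoate | C=C1CCC[C@]1(C)[C@@]1(C)CC=C(C)[C@@H](OC(=O)/C=C/c2ccc(O[Si](C)(C)C(C)(C)C)c(O[Si](C)(C)C(C)(C)C)c2)C1 | intermediate
25 | (1S,5S)-2,5-dimethyl-5-[(1S)-1-methyl-2-methylidenecyclopentyl]cyclohex-2-en-1-yl (2E)-3-(3,4-dihydroxyphenyl)prop-2-enoate | C=C1CCC[C@]1(C)[C@@]1(C)CC=C(C)[C@@H](OC(=O)/C=C/c2ccc(O)c(O)c2)C1 | target

## Step count and least certain steps

Total: 17 steps. Longest linear sequence: 16 steps (steps 1 to 14, 16 and 17); step 15 is a one-step branch.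

Step 8 (key step). The most likely failure is insufficient discrimination between the two diastereotopic CB5–CH2 bonds at the β-carbon elimination, because the controlling ligand sits on nickel while the carbon that becomes stereogenic is two bonds away and very hindered. Oligomerisation of the alkyne or a reversed alkyne orientation may also compete. The fallback uses known chemistry and gives up catalyst control. It sets out from 11 and 12 with the established achiral system (Ni(cod)2, PCy3, toluene, 100 °C), which should give 13 together with its CB1 epimer (5S)-5-[(1R,2R)-2-[(tert-butyldimethylsilyl)oxy]-1-methylcyclopentyl]-2,5-dimethyl-3-(trimethylsilyl)cyclohex-2-en-1-one F1. Because CA1 and CA5 are already fixed, the two are diastereomers and are to be separated by chromatography; the route is rejoined at 13.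

Step 9. The hydride has to enter on the ring face that carries the axial CB1 methyl, so the reagent-controlled delivery may be opposed by the ring and facial selectivity may be poor. The fallback sets out from 13 and uses the enantiomeric (S)-oxazaborolidine, presumably the matched pair, to make the CB5 epimer (1R,5R)-5-[(1R,2R)-2-[(tert-butyldimethylsilyl)oxy]-1-methylcyclopentyl]-2,5-dimethyl-3-(trimethylsilyl)cyclohex-2-en-1-ol F2. Mitsunobu inversion (4-nitrobenzoic acid, PPh3, DIAD, toluene) then gives (1S,5R)-5-[(1R,2R)-2-[(tert-butyldimethylsilyl)oxy]-1-methylcyclopentyl]-2,5-dimethyl-3-(trimethylsilyl)cyclohex-2-en-1-yl 4-nitrobenzoate F3; the allylic shift is blocked by the fully substituted, silyl-bearing CB3. Methanolysis (K2CO3, MeOH) returns to the route at 14.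

Step 11. Ionisation of the allylic CB5–O bond or acid-induced migration of the new CB3=CB4 alkene may compete with ipso-protonation. The hindered alkyl silyl ether may also be lost too slowly relative to the CB5 silyl ether. The fallback sets out from 15 and replaces the proton by an iodonium electrophile: NIS in (CF3)2CHOH at 0 °C should give tert-butyl{[(1S,5R)-5-[(1R,2R)-2-[(tert-butyldimethylsilyl)oxy]-1-methylcyclopentyl]-3-iodo-2,5-dimethylcyclohex-2-en-1-yl]oxy}diphenylsilane F4 without any strong acid. Formate reduction of the C–I bond (Pd(OAc)2, PPh3, HCO2H, Et3N, DMF, 60 °C) comes back to the route at 16, which is then isolated and taken to 17 by the mild acid methanolysis alone (p-TsOH·H2O, MeOH).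

Step 13. Enolisation of the ketone towards CA2 by the basic ylide, instead of addition to a carbonyl shielded by two contiguous quaternary carbons, would return starting ketone. The fallback is a Peterson olefination from 18. The less basic organocerium reagent (Me3SiCH2Li, CeCl3, THF, −78 °C) should add to give (2R)-2-[(1S,5S)-5-[(tert-butyldiphenylsilyl)oxy]-1,4-dimethylcyclohex-3-en-1-yl]-2-methyl-1-[(trimethylsilyl)methyl]cyclopentan-1-ol F5, and syn-elimination with KH in THF comes back to the route at 19.

## Further compounds

F1 | step 8 | (5S)-5-[(1R,2R)-2-[(tert-butyldimethylsilyl)oxy]-1-methylcyclopentyl]-2,5-dimethyl-3-(trimethylsilyl)cyclohex-2-en-1-one | CC(C)(C)[Si](C)(C)O[C@@H]1CCC[C@]1(C)[C@]1(C)CC([Si](C)(C)C)=C(C)C(=O)C1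
F2 | step 9 | (1R,5R)-5-[(1R,2R)-2-[(tert-butyldimethylsilyl)oxy]-1-methylcyclopentyl]-2,5-dimethyl-3-(trimethylsilyl)cyclohex-2-en-1-ol | CC(C)(C)[Si](C)(C)O[C@@H]1CCC[C@]1(C)[C@@]1(C)CC([Si](C)(C)C)=C(C)[C@H](O)C1
F3 | step 9 | (1S,5R)-5-[(1R,2R)-2-[(tert-butyldimethylsilyl)oxy]-1-methylcyclopentyl]-2,5-dimethyl-3-(trimethylsilyl)cyclohex-2-en-1-yl 4-nitrobenzoate | CC(C)(C)[Si](C)(C)O[C@@H]1CCC[C@]1(C)[C@@]1(C)CC([Si](C)(C)C)=C(C)[C@@H](OC(=O)c2ccc(cc2)[N+](=O)[O-])C1
F4 | step 11 | tert-butyl{[(1S,5R)-5-[(1R,2R)-2-[(tert-butyldimethylsilyl)oxy]-1-methylcyclopentyl]-3-iodo-2,5-dimethylcyclohex-2-en-1-yl]oxy}diphenylsilane | CC(C)(C)[Si](C)(C)O[C@@H]1CCC[C@]1(C)[C@@]1(C)CC(I)=C(C)[C@@H](O[Si](c2ccccc2)(c2ccccc2)C(C)(C)C)C1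
F5 | step 13 | (2R)-2-[(1S,5S)-5-[(tert-butyldiphenylsilyl)oxy]-1,4-dimethylcyclohex-3-en-1-yl]-2-methyl-1-[(trimethylsilyl)methyl]cyclopentan-1-ol (both configurations at C1) | C[Si](C)(C)CC1(O)CCC[C@]1(C)[C@@]1(C)CC=C(C)[C@@H](O[Si](c2ccccc2)(c2ccccc2)C(C)(C)C)C1
A1 | alternative 1 | (2S,4S)-2-(benzyloxy)-4-methyl-4-[(1R)-1-methyl-2-oxocyclopentyl]cyclohexan-1-one | O=C1CCC[C@]1(C)[C@@]1(C)CCC(=O)[C@@H](OCc2ccccc2)C1
A2 | alternative 1 | (4S,6Z)-4-(benzyloxy)-7-(1-hydroxycyclobutyl)-6-methylocta-1,6-dien-3-one | C=CC(=O)[C@@H](OCc1ccccc1)C/C(C)=C(C)\C1(O)CCC1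
A3 | alternative 2 | (1R,2S,6R)-6-[(6R)-6-methyl-1,4-dioxaspiro[4.4]nonan-6-yl]bicyclo[4.1.0]heptan-2-ol | O1CCOC12CCC[C@]2(C)[C@@]12C[C@H]2[C@@H](O)CCC1
A4 | alternative 2 | (1S)-3-[(6R)-6-methyl-1,4-dioxaspiro[4.4]nonan-6-yl]cyclohex-2-en-1-ol | O1CCOC12CCC[C@]2(C)C1=C[C@@H](O)CCC1
A5 | alternative 3 | methyl (1R,2S)-2-methyl-2-(8-methyl-1,4-dioxaspiro[4.5]decan-8-yl)-5-oxocyclopentane-1-carboxylate | COC(=O)[C@H]1C(=O)CC[C@]1(C)C1(C)CCC2(CC1)OCCO2
A6 | alternative 3 | methyl (6S)-2-diazo-6-(8-methyl-1,4-dioxaspiro[4.5]decan-8-yl)-3-oxoheptanoate | COC(=O)C(=[N+]=[N-])C(=O)CC[C@H](C)C1(C)CCC2(CC1)OCCO2
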